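Its constants were set for the occasion; the result is computed.

Target in these flasks is also a reactant: starting material makes it with reagent, then attacks it to give side product. So I look at the contest at each starting material molecule.

1. the best flask by amount of target, in percent of the starting material charged; "all alike" if 1.5 percentage points covers them all (beta / theta / zeta / gamma / all alike)
2. amount of target at the end, in percent of the starting material charged, beta
3. amount of target at the end, in percent of the starting material charged, theta
4. amount of target at the end, in percent of the starting material charged, zeta
5. amount of target at the end, in percent of the starting material charged, gamma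

the same everywhere: starting material 0.80 M; reagent 3.00 equiv; second substrate 0.200 equiv; time 2.0 h
- beta: temperature 50 °C
- theta: temperature 110 °C
- zeta: temperature 80 °C
- gamma: temperature 140 °C

- a species is counted by the starting material in it: one side product counts as two
- the constants hold at 50 °C; other temperatures follow from the activation energies and enthalpies

    starting material + reagent → target (k1 = 1.2 × 10⁻⁴ /M/s, Ea1 = 78.0 kJ/mol)
    second substrate + reagent → second product (k2 = 4.0 × 10⁻⁴ /M/s, Ea2 = 61.0 kJ/mol)
    starting material + second substrate → cross product (k3 = 0.0011 /M/s, Ea3 = 62.0 kJ/mol)
    target ⇌ isomer of the product (K4 = 15, k4 = 1.9 × 10⁻⁴ /s, Ea4 = 88.0 kJ/mol, ΔH4 = −90.0 kJ/mol)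
    reagent ⇌ dormant form (K5 = 0.10, k5 = 2.9 × 10⁻⁴ /s, Ea5 = 91.0 kJ/mol, ΔH5 = 39.0 kJ/mol)
    starting material + target → side product (k6 = 4.0 × 10⁻⁴ /M/s, Ea6 = 79.0 kJ/mol)
    (constants at 50 °C)

I follow one molecule of starting material in theta. It meets free reagent and adds a target, or it meets target and removes one. The odds are the rate constant of making times free reagent against the rate constant of attack times target. At 110 °C the ratio of those constants, the selectivity factor, is 0.283. Reagent also rests as dormant form, with an equilibrium constant here of 0.971, and it relaxes in 0.0976 min, far shorter than 2.0 h. So of 2.40 M charged, 1.22 M is free once that balance stands. The odds are even when target equals selectivity factor times free reagent, and I call that level the ceiling: 0.345 M, or 43.1% of the charge.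

But the ceiling sinks as reagent is used. Second substrate splits its two paths at a ratio of 1.0 at the start, so I let cross product take 0.0789 M of starting material, which leaves 0.721 M for the fork, and second product takes 0.0811 M of reagent. If the target ends near the ceiling, the making step uses about 0.533 M of reagent. Taking reagent at the midpoint of its use gives 1.06 M free and a ceiling of 0.301 M.

A second objection is that isomer shelters target. Target and isomer relax to their balance in 0.0264 min, far shorter than 2.0 h, and the constant here is 0.0791, so the pool of target and isomer has a ceiling of 0.324 M. A third objection is that a ceiling is approached, not reached. Summing the forks, the fraction u of the ceiling filled obeys: spent over pool ceiling = 2 ln(1/(1 − u)) − u. That gives u = 77.6%, and so I reckon theta at 29.2% target.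

Gamma's ceiling starts at 24.7%, below that figure. Zeta's ceiling starts at 64.9%, higher than theta's, but with its isomer constant of 0.872 its pool must reach 54.6% of the charge to match theta, which I take for a close call. For beta I give no figure: target turns to isomer at 1.9 × 10⁻⁴ /s while starting material turns to target at about 2.62 × 10⁻⁴ /s, so the first is slower than the second, and my pool argument needs it much faster. I commit to theta, narrowly.

The forecast, reasoning that “The flasks differ in how the target/isomer equilibrium falls”, names zeta, with 22% for beta, 5.5% for theta, 25.5% for zeta and 0.83% for gamma, and it differs from me on the best flask and on theta.

The simulation gives theta as best: beta 19.4%, theta 28.7%, zeta 24.6%, gamma 19.9%.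

Take the neighbour of theta with 1.80 equiv of reagent. Its starting ceiling scales to 0.207 M. I let cross product take 0.0989 M, which leaves 0.701 M. Reagent use brings the reckoned ceiling to 0.170 M. The same sum gives 90.6% of it, or 19.2% target. The neighbour flask holds 17.7% target beside 68.0% side product.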